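## Analysis of the target

Compound 17 is a twofold-symmetric biaryl made of two 5,6,7,8-tetrahydronaphthalen-2-ol halves joined through C1. In each half a benzene ring (ring A: C1–C4, C4a, C8a) carries the hydroxyl at C2 and a methyl group at C3, and a fused carbocycle (ring B: C4a, C5–C8, C8a) carries isopropyl at C5 and methyl at C8. Each half holds two benzylic stereocentres, C5 and C8, both S, which puts isopropyl and methyl cis in a 1,4-relationship across ring B; the halves are homochiral, so four centres must be set in one absolute sense. The biaryl bond has four ortho substituents (two hydroxyls and two C8a atoms, each followed by the C8 methine), so rotation should be slow, and the structure as written gives this axis no descriptor. The sensitive sites are the tertiary benzylic C–H bonds at C5 and C8 (hydride or hydrogen-atom abstraction would epimerise them or aromatise ring B to a naphthalene) and the electron-rich phenols, which rules out strong oxidants and hot strong acid late in the route. Two things make the synthesis hard: ring B has no functional group through which C5 could direct C8, and C8a is out of reach of electrophilic ring closure, because it is meta to the C2 oxygen and wedged between C1 and C4a, whereas a phenol directs to C1, C3 and C4a. The strategy reads this the other way round: C2 and C8a both flank C1, so if C8a starts out bearing oxygen, ring A is a 2-arylresorcinol; one oxygen stays as the C2 phenol and the other, as a triflate, lets palladium make the C8a–C8 bond onto a terminal alkene hung from C5.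

## Retrosynthetic reasoning

17 from 16. Both phenols are carried as methyl ethers, so the last operation is ether cleavage only. No C–C bond is cut here; the gain is that every organometallic and hydride step sees an inert oxygen at C2.

16 from 15. The two C8–H bonds are removed, giving exocyclic methylenes at C8 and C8'. This is chosen because an sp2 carbon at C8 is exactly what a Heck closure delivers. The forward hydrogenation must add hydrogen to the face of C8 anti to the C5 isopropyl group; because C5 is remote, a chiral catalyst has to carry most of the control.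

15 from 14 (the key disconnection). The C8a–C8 bond is cut in both halves. This is the one ring bond that electrophilic chemistry cannot make. Cutting it turns C8a into a carbon bearing a sulfonate (a former resorcinol oxygen) and C8 into the internal carbon of a monosubstituted alkene, and opens ring B to an arm whose only stereocentre is C5. The other ring-B bond to the arene, C4a–C5, is kept for a conjugate addition. Forward, palladium must insert into a C–O bond with two ortho substituents and close 6-exo, twice.

14 from 13 from 12. The triflates come from the phenols of 13, and these from the acetal ethers of 12. No skeletal bond changes; the acetal is chosen because it served as ortho-director earlier and leaves under acid that spares methyl ethers and alkenes.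

12 from 10 and 11. The C7–C8 bond is cut between a primary alkyl iodide and the vinyl nucleophile 11. The vinyl group is brought in late so that no alkene is present during the rhodium and hydride steps. Iodide 10 goes back through diol 9 to diester 8 by functional-group changes only.

8 from 6 and 7. The C4a–C5 bond is cut, giving an aryl boron compound and enoate 7. A benzylic centre carrying aryl, isopropyl and CH2 is the typical product of an asymmetric aryl conjugate addition to a β-isopropyl acrylate, so C5 is set here by a chiral catalyst. Doing both arms on one molecule lets the minor-face product be removed as a diastereomer.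

6 from 4 via 5. The two C–B bonds at C3 are cut back to C–H. On each ring of 4 the acetal ether has exactly one free ortho hydrogen and the methoxy group has none, so the lithiation to 5 has no choice of site.

4 from 2 via 3, and 2 from 1. The biaryl bond is cut to two molecules of aryllithium 3, formed at the hydrogen between the two oxygens of 2, the most acidic position of the ring. Making the biaryl first uses this position for C1 and leaves the next lithiation only C3. Compound 2 is the acetal ether of phenol 1, which already has the two oxygens differentiated.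

## Alternatives that were turned down

Alternative 1: Double Robinson-type annulation.
- Disconnection: in each half C4–C4a (Michael) and C1=C8a (aldol condensation) are cut. The target falls into two molecules of the terpene-derived enone A2, which supplies ring B with C5 in place, and the symmetrical bis-enone A3, whose central CH2–CH2 bond is the future biaryl bond.
- Forward key step: the enolate of A2 at the methylene next to the carbonyl (future C4a) adds to each terminal methylene of A3. The tetraketone condenses twice to the bis-trienone A1, an isomer of the target, which would aromatise by enolisation and migration of the C7=C8 double bond into ring A.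
- For: three or four operations, all thirty carbons from two cheap pieces, C5 from the chiral pool, no protecting groups.
- Against: A3 is a 1,4-diketone with two polymerisable isopropenyl ketone ends. Under base, the five-membered aldol (C3 of one half onto the carbonyl of the other, giving a cyclopentenone) is the usual fate of a 1,4-diketone and competes with the six-membered condensation onto a hindered conjugated ring carbonyl. The condensation must also create two tetrasubstituted alkenes on adjacent carbons.
- Decisive weakness: C8 is not a stereocentre in A1. It is created by the protonation that aromatises ring A, with only the remote C5 to guide it, so the cis relationship is left to thermodynamics, which in a 1,4-disubstituted tetralin need not favour cis.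
- Comparison: Alternative 1 is clearly stronger on step economy and on buying C5. The chosen route is about three times longer, but it gives every stereocentre its own control element and never has to build or aromatise a benzene ring, since the substitution pattern of ring A is present from compound 1.

Alternative 2: Silicon-tethered double [2+2+2] benzannulation.
- Disconnection: in each half C4a–C8a, C1–C2 and C3–C4 are cut, so each benzene ring is taken apart into three alkynes. The open-chain tetrayne A5 supplies C4≡C4a and C8a≡C1 of both halves (its central diyne bond is the biaryl bond). The bis(propynyl)silane A6 supplies C2≡C3 of both halves, with silicon tying the two C2 atoms together.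
- Forward key step: a cationic rhodium–bisphosphine catalyst effects two cyclotrimerisations to the silicon-bridged biaryl A4. Tamao–Fleming oxidation of the two aryl–silicon bonds would then give the diol.
- For: six C–C bonds and five rings in one step; the tether dictates that oxygen ends at C2 and methyl at C3. A chiral catalyst could in principle set the biaryl axis, and on that point it is stronger than the chosen route, which leaves the axis uncontrolled.
- Against: all four stereocentres must already be in A5, as two pairs of 1,4-related propargylic centres in an open chain, which costs a long linear synthesis with separate asymmetric steps. Each diyne terminus must pair with an alkyne of A6 and not with a second molecule of A5, although A6 (internal, silyl-substituted) is the least reactive alkyne present. The second cyclotrimerisation closes a strained silafluorene with four ortho substituents, and oxidising two hindered aryl–silicon bonds is at the limit of that chemistry.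
- Comparison: more convergent in the key step and better on the axis. The chosen route takes ring A ready-made, sets its stereocentres by two well-precedented catalytic reaction types, and keeps the risk in one palladium step of known type.

Alternative 3: Double Diels–Alder on a diynedione.
- Disconnection: C1–C8a and C2–C3 in each half, after replacing each hydroxyl by acetyl. This gives the diynedione A9 (central bond = biaryl bond) and two molecules of diene A8, a 1-propenylcyclohexene that would come from the cis ketone A10 by enol triflate formation on the methylene side and coupling with a propenyl metal.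
- Forward key step: two cycloadditions and aromatisation of the bis-cyclohexadiene by a high-potential quinone in the same flask give the diacetyl biaryl A7. Baeyer–Villiger oxidation and hydrolysis would convert acetyl into hydroxyl.
- For: both stereocentres of each half, already cis, are bought with A10. Here it is stronger than the chosen route, which needs two asymmetric catalytic steps. It is also very short.
- Against: both diene termini are alkylated, so the orientation rests only on the alkyl group at the inner diene carbon. The required orientation joins the hindered ring terminus (next to the C8 methyl) to the inner diyne carbon, twice, and the second cycloaddition must build the tetra-ortho-substituted biaryl position. The quinone needed for aromatisation is the type of reagent that abstracts benzylic hydride from C5 and C8 and would carry ring B on to a naphthalene. A10 is the less stable C2 epimer of its trans isomer, belongs to the less abundant enantiomeric series, and can epimerise during enolisation. A9 is prone to polymerisation.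
- Comparison: better on stereochemical economy, worse on regiochemical certainty and on compatibility of the oxidant with the benzylic centres. The chosen route has no regiochemical question, because every ring-A substituent is placed by directed metalation on an arene, and it uses no oxidant after the stereocentres exist.

Key step: step 10

Remarks on the chemistry:
- The structure as written fixes the four carbon stereocentres but not the sense of the hindered biaryl axis. The route fixes the former and carries both axial forms of the (S,S) series from step 4 on, to be separated as diastereomers at 16 or 17 if they do not interconvert.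
- 3-Methoxy-4-methylphenol (1), which already has the two oxygens differentiated, is taken as a catalogue compound.
- Biaryls 4–14 are named with one numbering (C1 biaryl carbon, C2 the oxygen that ends as triflate, C3 side-chain carbon, C5 methyl, C6 methoxy). In the twofold steps both arms react in the same operation, and the half-converted species carry no number.

## Route

Step 1
Reactants: 1 3-methoxy-4-methylphenol
Product: 2 2-methoxy-4-(methoxymethoxy)-1-methylbenzene
Conditions: NaH, MOMCl, THF, 0 °C to rt
Reagents that add atoms: chloromethyl methyl ether (MOMCl), COCCl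
Why: Williamson-type O-alkylation of the sodium phenoxide. The methoxymethyl ether is chosen because it is a strong ortho-director, survives organolithium, hydride and Grignard reagents, and later leaves under mild acid that does not touch the methyl ether.

Step 2
Reactants: 2 2-methoxy-4-(methoxymethoxy)-1-methylbenzene (two molecules)
Product: 4 6,6'-dimethoxy-2,2'-bis(methoxymethoxy)-5,5'-dimethyl-1,1'-biphenyl, via aryllithium 3 (not isolated)
Conditions: n-BuLi, THF, 0 °C to rt; then CuCl2 (anhydrous), −78 °C to rt
Reagents that add atoms: none
Why: Directed ortho-metalation removes the hydrogen between the two oxygens, which both activate it; transmetalation to divalent copper and reductive coupling of two aryl groups (oxidative homocoupling of an aryllithium) should give the tetra-ortho-oxygenated biaryl in one operation. The axis forms without control.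

Step 3
Reactants: 4 6,6'-dimethoxy-2,2'-bis(methoxymethoxy)-5,5'-dimethyl-1,1'-biphenyl
Product: 6 2,2'-[6,6'-dimethoxy-2,2'-bis(methoxymethoxy)-5,5'-dimethyl[1,1'-biphenyl]-3,3'-diyl]bis(4,4,5,5-tetramethyl-1,3,2-dioxaborolane), via 3,3'-dilithiobiaryl 5 (not isolated)
Conditions: n-BuLi, TMEDA, Et2O, 0 °C to rt; then i-PrOBpin, −78 °C to rt
Reagents that add atoms: 2-isopropoxy-4,4,5,5-tetramethyl-1,3,2-dioxaborolane (i-PrOBpin), CC(C)OB1OC(C)(C)C(C)(C)O1
Why: Second directed ortho-metalation: on each ring the methoxymethoxy group has one free ortho position (C3) and the methoxy group has none, so the twofold lithiation is unambiguous, as in the familiar 3,3'-dilithiation of acetal-protected biaryl diols. The borate ester traps both carbanions as pinacol boronates.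

Step 4
Reactants: 6 2,2'-[6,6'-dimethoxy-2,2'-bis(methoxymethoxy)-5,5'-dimethyl[1,1'-biphenyl]-3,3'-diyl]bis(4,4,5,5-tetramethyl-1,3,2-dioxaborolane); 7 ethyl (2E)-4-methylpent-2-enoate
Product: 8 diethyl (3S,3'S)-3,3'-[6,6'-dimethoxy-2,2'-bis(methoxymethoxy)-5,5'-dimethyl[1,1'-biphenyl]-3,3'-diyl]bis(4-methylpentanoate)
Conditions: [RhCl(C2H4)2]2 (3 mol%), (S)-BINAP (7 mol%), K3PO4 (aq, 0.5 equiv per boron), 7 (6 equiv), dioxane–H2O 10:1, 60 °C
Reagents that add atoms: none
Why: Rhodium-catalysed asymmetric conjugate addition of an arylboron reagent to an (E)-enoate (Hayashi–Miyaura reaction): transmetalation gives an aryl–rhodium–BINAP species that inserts the enoate and is protonated by water. The future C5 centre is set by the ligand: with (S)-BINAP the aryl group is expected on the 2-si face of the enoate, which is S here because isopropyl outranks CH2CO2Et; this assignment is to be confirmed on the first batch, the antipodal ligand being equally available. The arms react independently, so most minor-face addition ends in the (S,R) diastereomer and is removed by chromatography (Horeau-type amplification).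

Step 5
Reactants: 8 diethyl (3S,3'S)-3,3'-[6,6'-dimethoxy-2,2'-bis(methoxymethoxy)-5,5'-dimethyl[1,1'-biphenyl]-3,3'-diyl]bis(4-methylpentanoate)
Product: 9 (3S,3'S)-3,3'-[6,6'-dimethoxy-2,2'-bis(methoxymethoxy)-5,5'-dimethyl[1,1'-biphenyl]-3,3'-diyl]bis(4-methylpentan-1-ol)
Conditions: LiAlH4, THF, 0 °C to rt
Reagents that add atoms: none
Why: Hydride reduction of both esters to primary alcohols. Acetals, aryl ethers and the benzylic stereocentres are inert to LiAlH4.

Step 6
Reactants: 9 (3S,3'S)-3,3'-[6,6'-dimethoxy-2,2'-bis(methoxymethoxy)-5,5'-dimethyl[1,1'-biphenyl]-3,3'-diyl]bis(4-methylpentan-1-ol)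
Product: 10 3,3'-bis[(3S)-1-iodo-4-methylpentan-3-yl]-6,6'-dimethoxy-2,2'-bis(methoxymethoxy)-5,5'-dimethyl-1,1'-biphenyl
Conditions: I2, PPh3, imidazole, CH2Cl2, 0 °C to rt
Reagents that add atoms: iodine, II
Why: Appel-type iodination: the alkoxyphosphonium ions are displaced by iodide at primary carbons under near-neutral conditions that the acetals tolerate. The stereocentres are two carbons away.

Step 7
Reactants: 10 3,3'-bis[(3S)-1-iodo-4-methylpentan-3-yl]-6,6'-dimethoxy-2,2'-bis(methoxymethoxy)-5,5'-dimethyl-1,1'-biphenyl; 11 vinylmagnesium bromide
Product: 12 6,6'-dimethoxy-2,2'-bis(methoxymethoxy)-5,5'-dimethyl-3,3'-bis[(3S)-2-methylhept-6-en-3-yl]-1,1'-biphenyl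
Conditions: 11 (6 equiv), CuI (20 mol%), THF–DMPU, −30 to 0 °C
Reagents that add atoms: none
Why: Copper-catalysed cross-coupling of a primary alkyl iodide with a vinyl Grignard reagent, through an alkyl(vinyl)copper intermediate, adds C8 and the future exocyclic carbon to each arm. Low temperature and the polar co-solvent favour substitution over elimination; ethers and acetals are inert.

Step 8
Reactants: 12 6,6'-dimethoxy-2,2'-bis(methoxymethoxy)-5,5'-dimethyl-3,3'-bis[(3S)-2-methylhept-6-en-3-yl]-1,1'-biphenyl
Product: 13 6,6'-dimethoxy-5,5'-dimethyl-3,3'-bis[(3S)-2-methylhept-6-en-3-yl][1,1'-biphenyl]-2,2'-diol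
Conditions: HCl (3 M aq), MeOH–THF, 45 °C
Reagents that add atoms: none
Why: Acid-catalysed acetal exchange with methanol removes both methoxymethyl groups as dimethoxymethane. Aryl methyl ethers and isolated terminal alkenes are stable to dilute acid at this temperature.

Step 9
Reactants: 13 6,6'-dimethoxy-5,5'-dimethyl-3,3'-bis[(3S)-2-methylhept-6-en-3-yl][1,1'-biphenyl]-2,2'-diol
Product: 14 6,6'-dimethoxy-5,5'-dimethyl-3,3'-bis[(3S)-2-methylhept-6-en-3-yl][1,1'-biphenyl]-2,2'-diyl bis(trifluoromethanesulfonate)
Conditions: Tf2O, pyridine, CH2Cl2, 0 °C
Reagents that add atoms: trifluoromethanesulfonic anhydride (Tf2O), O=S(=O)(OS(=O)(=O)C(F)(F)F)C(F)(F)F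
Why: O-Sulfonylation of the phenols. Each hydroxyl is flanked by the biaryl bond and the branched side chain, but triflic anhydride with pyridine is reactive enough for hindered phenols, and nothing else in 13 is nucleophilic.

Step 10
Reactants: 14 6,6'-dimethoxy-5,5'-dimethyl-3,3'-bis[(3S)-2-methylhept-6-en-3-yl][1,1'-biphenyl]-2,2'-diyl bis(trifluoromethanesulfonate)
Product: 15 (5S,5'S)-2,2'-dimethoxy-3,3'-dimethyl-8,8'-dimethylidene-5,5'-di(propan-2-yl)-5,5',6,6',7,7',8,8'-octahydro-1,1'-binaphthalene
Conditions: Pd(OAc)2 (20 mol%), dppp (1,3-bis(diphenylphosphanyl)propane, 24 mol%), 1,2,2,6,6-pentamethylpiperidine (4 equiv), DMA, 110 °C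
Reagents that add atoms: none
Why: Twofold intramolecular Heck reaction; the closest known type is the 6-exo cyclisation of 2-(pent-4-enyl)aryl triflates to 1-methylenetetralins. Pd(OAc)2 is reduced by the phosphine, and the chelated zerovalent palladium inserts into each C8a–O bond to give a cationic arylpalladium triflate; a chelating bisphosphine in a polar solvent is chosen because triflates ionise in this manifold, whereas monoligated palladium carrying a very bulky trialkylphosphine prefers aryl halides and reacts sluggishly with triflates. The cationic divalent palladium binds the pendant alkene and inserts it syn in the 6-exo-trig mode, so C8a bonds to the internal alkene carbon (C8) and palladium moves to the terminal carbon, closing ring B of one half and then, by the same sequence, of the other. The only β-hydrogen available to the primary alkylpalladium is on C8, so β-hydride elimination can only give the exocyclic C8=CH2, and the amine base takes up triflic acid and returns zerovalent palladium. No stereocentre is formed, and C5, set in step 4, is remote from the metal and is carried through unchanged. The step needs 6-exo over 7-endo closure, which the three-carbon tether (C5, C6, C7) between C4a and the alkene secures, since 6-exo insertion puts palladium on the unhindered terminal carbon. It also needs the product double bond to stay exocyclic and the alkene of the still open arm to stay terminal, which the hindered amine base, the absence of halide and stopping at full conversion are meant to secure. The hindrance at C8a is partly self-compensating, because the second ortho substituent is the tether itself and holds the alkene beside palladium once the C–O bond is broken.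

Step 11
Reactants: 15 (5S,5'S)-2,2'-dimethoxy-3,3'-dimethyl-8,8'-dimethylidene-5,5'-di(propan-2-yl)-5,5',6,6',7,7',8,8'-octahydro-1,1'-binaphthalene
Product: 16 (5S,5'S,8S,8'S)-2,2'-dimethoxy-3,3',8,8'-tetramethyl-5,5'-di(propan-2-yl)-5,5',6,6',7,7',8,8'-octahydro-1,1'-binaphthalene
Conditions: H2 (1 bar), [Ir(cod)((S)-tBu-PHOX)][B(C6H3(CF3)2)4] (2 mol% per alkene; tBu-PHOX = 4-tert-butyl-2-[2-(diphenylphosphanyl)phenyl]-4,5-dihydro-1,3-oxazole), CH2Cl2, 0 °C to rt
Reagents that add atoms: none
Why: Iridium-catalysed asymmetric hydrogenation of an unfunctionalised 1,1-disubstituted alkene: the cationic iridium dihydride with the P,N ligand delivers both hydrogens to one face of C8=CH2. Both C8 centres are set by the catalyst, helped by the C5 isopropyl group, which disfavours approach to its own face; hydrogen anti to isopropyl leaves methyl and isopropyl cis (8S). The (S)-ligand is entered provisionally and the antipode that matches the substrate bias is fixed by one trial with each; the low pressure limits double-bond migration.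

Step 12
Reactants: 16 (5S,5'S,8S,8'S)-2,2'-dimethoxy-3,3',8,8'-tetramethyl-5,5'-di(propan-2-yl)-5,5',6,6',7,7',8,8'-octahydro-1,1'-binaphthalene
Product: 17 (5S,5'S,8S,8'S)-3,3',8,8'-tetramethyl-5,5'-di(propan-2-yl)-5,5',6,6',7,7',8,8'-octahydro[1,1'-binaphthalene]-2,2'-diol
Conditions: BBr3, CH2Cl2, −78 to 0 °C; then H2O
Reagents that add atoms: none
Why: Lewis-acid cleavage of aryl methyl ethers: BBr3 coordinates the ether oxygen, bromide removes the methyl group, and hydrolysis of the aryloxyboron species frees both phenols. The low temperature keeps the benzylic C–H bonds at C5 and C8 untouched.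

## Compound list

1 | 3-methoxy-4-methylphenol | Cc1ccc(O)cc1OC | starting material
2 | 2-methoxy-4-(methoxymethoxy)-1-methylbenzene | COCOc1ccc(C)c(OC)c1 | intermediate
3 | [2-methoxy-6-(methoxymethoxy)-3-methylphenyl]lithium (aryllithium, not isolated) | [Li]c1c(OCOC)ccc(C)c1OC | intermediate
4 | 6,6'-dimethoxy-2,2'-bis(methoxymethoxy)-5,5'-dimethyl-1,1'-biphenyl | COCOc1ccc(C)c(OC)c1-c1c(OC)c(C)ccc1OCOC | intermediate
5 | 3,3'-dilithio-6,6'-dimethoxy-2,2'-bis(methoxymethoxy)-5,5'-dimethyl-1,1'-biphenyl (not isolated) | COCOc1c([Li])cc(C)c(OC)c1-c1c(OC)c(C)cc([Li])c1OCOC | intermediate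
6 | 2,2'-[6,6'-dimethoxy-2,2'-bis(methoxymethoxy)-5,5'-dimethyl[1,1'-biphenyl]-3,3'-diyl]bis(4,4,5,5-tetramethyl-1,3,2-dioxaborolane) | COCOc1c(B2OC(C)(C)C(C)(C)O2)cc(C)c(OC)c1-c1c(OC)c(C)cc(B2OC(C)(C)C(C)(C)O2)c1OCOC | intermediate
7 | ethyl (2E)-4-methylpent-2-enoate | CCOC(=O)/C=C/C(C)C | starting material
8 | diethyl (3S,3'S)-3,3'-[6,6'-dimethoxy-2,2'-bis(methoxymethoxy)-5,5'-dimethyl[1,1'-biphenyl]-3,3'-diyl]bis(4-methylpentanoate) | Cc1cc([C@@H](CC(=O)OCC)C(C)C)c(OCOC)c(-c2c(OC)c(C)cc([C@@H](CC(=O)OCC)C(C)C)c2OCOC)c1OC | intermediate
9 | (3S,3'S)-3,3'-[6,6'-dimethoxy-2,2'-bis(methoxymethoxy)-5,5'-dimethyl[1,1'-biphenyl]-3,3'-diyl]bis(4-methylpentan-1-ol) | Cc1cc([C@@H](CCO)C(C)C)c(OCOC)c(-c2c(OC)c(C)cc([C@@H](CCO)C(C)C)c2OCOC)c1OC | intermediate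
10 | 3,3'-bis[(3S)-1-iodo-4-methylpentan-3-yl]-6,6'-dimethoxy-2,2'-bis(methoxymethoxy)-5,5'-dimethyl-1,1'-biphenyl | Cc1cc([C@@H](CCI)C(C)C)c(OCOC)c(-c2c(OC)c(C)cc([C@@H](CCI)C(C)C)c2OCOC)c1OC | intermediate
11 | vinylmagnesium bromide | C=C[Mg]Br | starting material
12 | 6,6'-dimethoxy-2,2'-bis(methoxymethoxy)-5,5'-dimethyl-3,3'-bis[(3S)-2-methylhept-6-en-3-yl]-1,1'-biphenyl | Cc1cc([C@@H](CCC=C)C(C)C)c(OCOC)c(-c2c(OC)c(C)cc([C@@H](CCC=C)C(C)C)c2OCOC)c1OC | intermediate
13 | 6,6'-dimethoxy-5,5'-dimethyl-3,3'-bis[(3S)-2-methylhept-6-en-3-yl][1,1'-biphenyl]-2,2'-diol | Cc1cc([C@@H](CCC=C)C(C)C)c(O)c(-c2c(OC)c(C)cc([C@@H](CCC=C)C(C)C)c2O)c1OC | intermediate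
14 | 6,6'-dimethoxy-5,5'-dimethyl-3,3'-bis[(3S)-2-methylhept-6-en-3-yl][1,1'-biphenyl]-2,2'-diyl bis(trifluoromethanesulfonate) | Cc1cc([C@@H](CCC=C)C(C)C)c(OS(=O)(=O)C(F)(F)F)c(-c2c(OC)c(C)cc([C@@H](CCC=C)C(C)C)c2OS(=O)(=O)C(F)(F)F)c1OC | intermediate
15 | (5S,5'S)-2,2'-dimethoxy-3,3'-dimethyl-8,8'-dimethylidene-5,5'-di(propan-2-yl)-5,5',6,6',7,7',8,8'-octahydro-1,1'-binaphthalene | Cc1cc2c(c(-c3c(OC)c(C)cc4c3C(=C)CC[C@H]4C(C)C)c1OC)C(=C)CC[C@H]2C(C)C | intermediate
16 | (5S,5'S,8S,8'S)-2,2'-dimethoxy-3,3',8,8'-tetramethyl-5,5'-di(propan-2-yl)-5,5',6,6',7,7',8,8'-octahydro-1,1'-binaphthalene | Cc1cc2c(c(-c3c(OC)c(C)cc4c3[C@@H](C)CC[C@H]4C(C)C)c1OC)[C@@H](C)CC[C@H]2C(C)C | intermediate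
17 | (5S,5'S,8S,8'S)-3,3',8,8'-tetramethyl-5,5'-di(propan-2-yl)-5,5',6,6',7,7',8,8'-octahydro[1,1'-binaphthalene]-2,2'-diol | Cc1cc2c(c(-c3c(O)c(C)cc4c3[C@@H](C)CC[C@H]4C(C)C)c1O)[C@@H](C)CC[C@H]2C(C)C | target

## Step count and least certain steps

Total step count: 12. Longest linear sequence: 12 steps (1 to 17); compounds 7 and 11 are purchased.

**Step 10 (key step).**
- What may go wrong: insertion of palladium into the C8a–O bond, which has two ortho substituents on an electron-rich ring, is slow. The palladium hydride released by the first ring closure then has time to move the terminal double bond of the still open arm inward, after which that arm can no longer close 6-exo, and to move the exocyclic double bond of the closed half into the ring. Sulfur–oxygen cleavage of the triflate back to the phenol is a further drain.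
- Fallback: replace the alkene acceptor by an alkyne and the Heck reaction by a reductive 6-exo-dig carbopalladation. The alkenylpalladium formed has no β-hydrogen, no palladium hydride meets an alkene, and forcing conditions can be used. It sets out from diiodide 10. Alkylation with lithium (trimethylsilyl)acetylide in THF–DMPU should give 6,6'-dimethoxy-2,2'-bis(methoxymethoxy)-5,5'-dimethyl-3,3'-bis[(3S)-2-methyl-7-(trimethylsilyl)hept-6-yn-3-yl]-1,1'-biphenyl F1. HCl in MeOH should give the corresponding 2,2'-diol F2, and Tf2O with pyridine its bis(trifluoromethanesulfonate) F3. With Pd(OAc)2, PPh3 and HCO2Na in DMF at 100 °C, syn addition of aryl and palladium across each alkyne and reduction by formate should give the (E,E)-bis(alkenylsilane) (5S,5'S,8E,8'E)-2,2'-dimethoxy-3,3'-dimethyl-5,5'-di(propan-2-yl)-8,8'-bis[(trimethylsilyl)methylidene]-5,5',6,6',7,7',8,8'-octahydro-1,1'-binaphthalene F4. Protodesilylation with CF3CO2H in CH2Cl2 at 0 °C returns to the route at 15.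

**Step 11.**
- What may go wrong: poor facial selectivity, because three elements act on the same alkene (the catalyst, the remote C5 centre and the sense of the biaryl axis, whose ortho substituents sit above and below C8) and may oppose each other in one axial form. Catalyst-induced migration of the double bond into the ring, giving an alkene that is reduced with a different facial preference, is the second risk.
- Fallback: move stereocontrol onto the trisubstituted alkene, the substrate class on which iridium P,N catalysts exert their strongest control. It sets out from 15. RhCl3·3H2O in EtOH (or catalytic TsOH) should move both double bonds into ring B, giving (5S,5'S)-2,2'-dimethoxy-3,3',8,8'-tetramethyl-5,5'-di(propan-2-yl)-5,5',6,6'-tetrahydro-1,1'-binaphthalene F5. Hydrogenation of F5 with the iridium catalyst of step 11, ligand antipode chosen by trial, returns to the route at 16.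

**Step 4.**
- What may go wrong: protodeboronation of the ortho-alkoxy arylboron species faster than insertion of the β-branched enoate, leaving one or both arms as C–H, or insufficient facial selectivity.
- Fallback: auxiliary control with an aryl–copper nucleophile in place of catalyst control with aryl–rhodium. It sets out from biaryl 4. Lithiation as in step 3 gives 5, which is transmetalated with MgBr2·OEt2 and CuBr·SMe2 and added to (4S)-3-[(2E)-4-methylpent-2-enoyl]-4-phenyl-1,3-oxazolidin-2-one F6, made by N-acylation of the commercial auxiliary. In the magnesium-chelated imide the aryl group adds anti to the 4-phenyl group, which for this auxiliary corresponds to 3S, giving (4S,4'S)-3,3'-{[6,6'-dimethoxy-2,2'-bis(methoxymethoxy)-5,5'-dimethyl[1,1'-biphenyl]-3,3'-diyl]bis[(3S)-4-methyl-1-oxopentane-3,1-diyl]}bis(4-phenyl-1,3-oxazolidin-2-one) F7. LiBH4 removes the auxiliary reductively and returns to the route at diol 9.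

**Step 2.**
- What may go wrong: the arylcopper species of divalent copper break down by electron transfer instead of coupling (recovery of 2, aryl chloride), made worse by the two ortho substituents.
- Fallback: classical two-stage biaryl synthesis. It sets out from 2. Lithiation as in step 2 and quenching with I2 should give 3-iodo-2-methoxy-4-(methoxymethoxy)-1-methylbenzene F8. Ullmann homocoupling with activated copper powder in DMF at 150 °C returns to the route at 4.

**Step 7.**
- What may go wrong: dehydrohalogenation or halogen–magnesium exchange of the iodide, and displacement of iodide by the neighbouring acetal oxygen (chroman formation), competing with a slow coupling.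
- Fallback: substitution by an acetylide followed by semi-reduction. It sets out from 10. Lithium acetylide–ethylenediamine complex in DMSO should give 6,6'-dimethoxy-2,2'-bis(methoxymethoxy)-5,5'-dimethyl-3,3'-bis[(3S)-2-methylhept-6-yn-3-yl]-1,1'-biphenyl F9. Semi-hydrogenation (H2, Pd/CaCO3 poisoned with Pb(OAc)2, quinoline) returns to the route at 12.

## Further compounds

F1 | step 10 | 6,6'-dimethoxy-2,2'-bis(methoxymethoxy)-5,5'-dimethyl-3,3'-bis[(3S)-2-methyl-7-(trimethylsilyl)hept-6-yn-3-yl]-1,1'-biphenyl | Cc1cc([C@@H](CCC#C[Si](C)(C)C)C(C)C)c(OCOC)c(-c2c(OC)c(C)cc([C@@H](CCC#C[Si](C)(C)C)C(C)C)c2OCOC)c1OC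
F2 | step 10 | 6,6'-dimethoxy-5,5'-dimethyl-3,3'-bis[(3S)-2-methyl-7-(trimethylsilyl)hept-6-yn-3-yl][1,1'-biphenyl]-2,2'-diol | Cc1cc([C@@H](CCC#C[Si](C)(C)C)C(C)C)c(O)c(-c2c(OC)c(C)cc([C@@H](CCC#C[Si](C)(C)C)C(C)C)c2O)c1OC
F3 | step 10 | 6,6'-dimethoxy-5,5'-dimethyl-3,3'-bis[(3S)-2-methyl-7-(trimethylsilyl)hept-6-yn-3-yl][1,1'-biphenyl]-2,2'-diyl bis(trifluoromethanesulfonate) | Cc1cc([C@@H](CCC#C[Si](C)(C)C)C(C)C)c(OS(=O)(=O)C(F)(F)F)c(-c2c(OC)c(C)cc([C@@H](CCC#C[Si](C)(C)C)C(C)C)c2OS(=O)(=O)C(F)(F)F)c1OC
F4 | step 10 | (5S,5'S,8E,8'E)-2,2'-dimethoxy-3,3'-dimethyl-5,5'-di(propan-2-yl)-8,8'-bis[(trimethylsilyl)methylidene]-5,5',6,6',7,7',8,8'-octahydro-1,1'-binaphthalene | Cc1cc2c(c(-c3c(OC)c(C)cc4c3/C(=C/[Si](C)(C)C)CC[C@H]4C(C)C)c1OC)/C(=C/[Si](C)(C)C)CC[C@H]2C(C)C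
F5 | step 11 | (5S,5'S)-2,2'-dimethoxy-3,3',8,8'-tetramethyl-5,5'-di(propan-2-yl)-5,5',6,6'-tetrahydro-1,1'-binaphthalene | Cc1cc2c(c(-c3c(OC)c(C)cc4c3C(C)=CC[C@H]4C(C)C)c1OC)C(C)=CC[C@H]2C(C)C
F6 | step 4 | (4S)-3-[(2E)-4-methylpent-2-enoyl]-4-phenyl-1,3-oxazolidin-2-one | CC(C)/C=C/C(=O)N1[C@@H](c2ccccc2)COC1=O
F7 | step 4 | (4S,4'S)-3,3'-{[6,6'-dimethoxy-2,2'-bis(methoxymethoxy)-5,5'-dimethyl[1,1'-biphenyl]-3,3'-diyl]bis[(3S)-4-methyl-1-oxopentane-3,1-diyl]}bis(4-phenyl-1,3-oxazolidin-2-one) | Cc1cc([C@@H](CC(=O)N2[C@@H](c3ccccc3)COC2=O)C(C)C)c(OCOC)c(-c2c(OC)c(C)cc([C@@H](CC(=O)N3[C@@H](c4ccccc4)COC3=O)C(C)C)c2OCOC)c1OC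
F8 | step 2 | 3-iodo-2-methoxy-4-(methoxymethoxy)-1-methylbenzene | COCOc1ccc(C)c(OC)c1I
F9 | step 7 | 6,6'-dimethoxy-2,2'-bis(methoxymethoxy)-5,5'-dimethyl-3,3'-bis[(3S)-2-methylhept-6-yn-3-yl]-1,1'-biphenyl | Cc1cc([C@@H](CCC#C)C(C)C)c(OCOC)c(-c2c(OC)c(C)cc([C@@H](CCC#C)C(C)C)c2OCOC)c1OC
A1 | alternative 1 | (5S,5'S)-3,3',8,8'-tetramethyl-5,5'-di(propan-2-yl)-4,4',4a,4'a,5,5',6,6'-octahydro[1,1'-binaphthalene]-2,2'(3H,3'H)-dione (bis-trienone) | CC1CC2C(=C(C3=C4C(C)=CC[C@@H](C(C)C)C4CC(C)C3=O)C1=O)C(C)=CC[C@H]2C(C)C
A2 | alternative 1 | (5R)-2-methyl-5-(propan-2-yl)cyclohex-2-en-1-one ((R)-carvotanacetone) | CC1=CC[C@@H](C(C)C)CC1=O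
A3 | alternative 1 | 2,7-dimethylocta-1,7-diene-3,6-dione | C=C(C)C(=O)CCC(=O)C(C)=C
A4 | alternative 2 | 9,9-di(propan-2-yloxy)-9-silafluorene carrying both tetralin rings (the target skeleton with Si(OiPr)2 bridging C2 and C2') | Cc1cc2c(c3c1[Si](OC(C)C)(OC(C)C)c1c(C)cc4c(c1-3)[C@@H](C)CC[C@H]4C(C)C)[C@@H](C)CC[C@H]2C(C)C
A5 | alternative 2 | (3S,6S,11S,14S)-6,11-dimethyl-3,14-di(propan-2-yl)hexadeca-1,7,9,15-tetrayne | C#C[C@H](C(C)C)CC[C@H](C)C#CC#C[C@@H](C)CC[C@@H](C(C)C)C#C
A6 | alternative 2 | di(propan-2-yloxy)di(prop-1-yn-1-yl)silane | CC#C[Si](OC(C)C)(OC(C)C)C#CC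
A7 | alternative 3 | 1,1'-[(5S,5'S,8S,8'S)-3,3',8,8'-tetramethyl-5,5'-di(propan-2-yl)-5,5',6,6',7,7',8,8'-octahydro[1,1'-binaphthalene]-2,2'-diyl]di(ethan-1-one) | Cc1cc2c(c(-c3c(C(C)=O)c(C)cc4c3[C@@H](C)CC[C@H]4C(C)C)c1C(C)=O)[C@@H](C)CC[C@H]2C(C)C
A8 | alternative 3 | (3S,6S)-3-methyl-6-(propan-2-yl)-1-[(1E)-prop-1-en-1-yl]cyclohex-1-ene | C/C=C/C1=C[C@@H](C)CC[C@H]1C(C)C
A9 | alternative 3 | octa-3,5-diyne-2,7-dione | CC(=O)C#CC#CC(C)=O
A10 | alternative 3 | (2S,5S)-5-methyl-2-(propan-2-yl)cyclohexan-1-one ((2S,5S)-isomenthone) | O=C1C[C@@H](C)CC[C@H]1C(C)C
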